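The readings are simulated for an exercise; scatter was added.

**The vessel.** Each closed, stirred flask holds J and L at constant volume, and each exchange on J takes one L.

| flask | J | L | remark | time |
|---|---|---|---|---|
| Monday's | 0.80 M | 0.93 M | run made earlier |  |
| Friday's | 0.80 M | 1.5 M | run made earlier |  |
| grey | 0.80 M | 0.800 M |  | 3.0 d |
| blue | 0.80 M | 1.20 M |  | 3.0 d |
| teal | 0.80 M | 2.40 M |  | 3.0 d |

| run | time / h | G / % | J / % |
|---|---|---|---|
| Monday's | 10.0 | 28.9 | 22.7 |
| Monday's | 20.0 | 28.5 | 22.0 |
| Monday's | 25.0 | 27.8 | 23.0 |
| Monday's | 40.0 | 28.8 | 21.4 |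
| Friday's | 3.00 | 45.5 | 4.8 |
| Friday's | 6.00 | 47.4 | 5.8 |
| Friday's | 15.0 | 47.9 | 4.8 |
| Friday's | 40.0 | 47.0 | 5.6 |

(standard deviation of a reading: 0.5 percentage points)



* final G, as a percentage of the J charged, for each flask in turn (grey, blue, teal)

**Ligand budget.** The ligand budget is L charged per J charged, and for teal it is 3.00. Friday's budget is 1.88. If a singly exchanged complex were the sole unseen form, Friday's 40.0 h readings would account for L equal to 141 % of the J charged. That leaves 0.461 unaccounted for. I take L as the limiting reagent and place this gap in a third exchange on G, which puts 23.1 % of the J charged in that product on Friday.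

**My bracket.** If L is spent, teal's budget of 3.00 takes every J to that product, so my lower bound for G is zero. For the upper bound, Friday's readings stand near their plateau by 3.00 h, so I take that product as present by then, with [G] and [L] below their later reading and charge on the way, which gives a rate constant of at least 3.03 × 10⁻⁵ /M/s. Late in teal, I expect [G] and [L] to be equal and to fall at second order, so I put G below 15.9 %, an estimate that counts the whole 3.0 d as that late stretch.

**The forecast.** The forecast reads the plateaux as equilibrium, “so these are equilibria”, and gives 24.3 %, 38.1 % and 62 %. Its teal value stands above my ceiling.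

**The flasks.** They give 22.7 %, 39.4 % and 1.90 %, and teal lies below the ceiling.

    J + L → Q + X (k = 8.90 × 10⁻⁴ /M/s)
    X + L → Q + G (k = 5.80 × 10⁻⁴ /M/s)
    G + L → Z (k = 2.50 × 10⁻⁴ /M/s)

In blue, the step consuming G has 0.43 of the rate constant of the step making it; L stands at 0 % of its charge with X 37.5 %, G 39.4 % and Z 11.2 %, which count to 1.50 equivalents against a budget of 1.50. Teal, with its budget of 3.00, stands at 3.00 d with Z 98.1 %, G 1.90 % and L 0.64 % of its charge.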